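**Retrosynthetic overview**
- The two identical quinone rings are not built. Both come from commercial 1,2,4,5-tetramethoxybenzene and are unveiled together at the end (phenol acetate, oxidative demethylation with (NH4)2Ce(NO3)6, deacetylation), so there is no ring-forming step.
- The OH/OMe distinction on each ring comes from a benzylic ketone: BCl3 cleaves only a methoxy group ortho to C=O, and the ketone is then reduced to CH2.
- Key disconnection: the C2–C3 and C11–C12 bonds of the C13 tether, made by a two-fold directed aldol addition of the lithium enolate of 1-(2,3,5,6-tetramethoxy-4-methylphenyl)ethanone to nonanedial (2 + 9 + 2 carbons), followed by dehydration and hydrogenation.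
- The aryl methyl ketone comes from tetramethoxybenzene by two successive ortho-lithiations (MeI, then N-methoxy-N-methylacetamide); nonanedial comes from nonane-1,9-diol.

Assumption: the target is read as two 2-hydroxy-5-methoxy-6-methyl-1,4-benzoquinone units joined at C-3 by a (CH2)13 chain (C29H40O8); it has no stereocentre and is achiral, so no enantiomer has to be chosen.

**Step 1**
Reactants: 1 1,2,4,5-tetramethoxybenzene
Product: 3 2,3,5,6-tetramethoxytoluene, via aryllithium 2 (not isolated)
Conditions: n-BuLi (1.05 equiv), THF, 0 °C → rt, 1 h; then MeI, 0 °C → rt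
Reagents that add atoms: iodomethane, CI
Why: Directed ortho-metalation removes a ring proton flanked by two methoxy groups and the aryllithium is methylated by SN2 on iodomethane, one equivalent of base keeping it to mono-substitution.

**Step 2**
Reactants: 3 2,3,5,6-tetramethoxytoluene
Product: 6 1-(2,3,5,6-tetramethoxy-4-methylphenyl)ethan-1-one, via methylated aryllithium 4 (not isolated), via lithium hemiaminal adduct 5 (not isolated)
Conditions: n-BuLi (1.1 equiv), TMEDA, THF, 0 °C → rt; then MeC(O)N(OMe)Me, −78 → 0 °C; 1 M HCl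
Reagents that add atoms: N-methoxy-N-methylacetamide, CC(=O)N(C)OC
Why: A second directed ortho-metalation at the only ring C–H left is followed by a Weinreb ketone synthesis, whose chelated tetrahedral adduct prevents over-addition.

**Step 3**
Reactants: 7 nonane-1,9-diol
Product: 8 nonanedial
Conditions: TEMPO (10 mol %), PhI(OAc)2 (2.2 equiv), CH2Cl2, rt; short silica plug, used fresh
Reagents that add atoms: none
Why: Oxoammonium-mediated (TEMPO) oxidation of primary alcohols stops cleanly at the aldehyde in anhydrous CH2Cl2.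

**Step 4**
Reactants: 6 1-(2,3,5,6-tetramethoxy-4-methylphenyl)ethan-1-one (2.3 equiv); 8 nonanedial (1.0 equiv)
Product: 10 3,11-dihydroxy-1,13-bis(2,3,5,6-tetramethoxy-4-methylphenyl)tridecane-1,13-dione (rac/meso mixture), via lithium enolate 9 (not isolated)
Conditions: LiN(iPr)2 (commercial, 2.3 equiv), THF, −78 °C, 45 min; then 8, −78 °C, 1 h; AcOH quench at −78 °C
Reagents that add atoms: none
Why: Directed aldol addition of the preformed lithium enolate of a methyl ketone (one enolisable site only) to both aldehyde groups at low temperature; the two carbinol centres form without control, which is harmless because step 5 removes both.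

**Step 5**
Reactants: 10 3,11-dihydroxy-1,13-bis(2,3,5,6-tetramethoxy-4-methylphenyl)tridecane-1,13-dione
Product: 12 (2E,11E)-1,13-bis(2,3,5,6-tetramethoxy-4-methylphenyl)trideca-2,11-diene-1,13-dione, via bis-mesylate 11 (not isolated)
Conditions: MsCl (3 equiv), Et3N (8 equiv), CH2Cl2, 0 °C → rt, 12 h
Reagents that add atoms: none
Why: Mesylation of the β-hydroxy ketones and E1cB elimination give the conjugated enones, the E geometry being the thermodynamically preferred one.

**Step 6**
Reactants: 12 (2E,11E)-1,13-bis(2,3,5,6-tetramethoxy-4-methylphenyl)trideca-2,11-diene-1,13-dione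
Product: 13 1,13-bis(2,3,5,6-tetramethoxy-4-methylphenyl)tridecane-1,13-dione
Conditions: H2 (1 atm), 10 % Pd/C, EtOAc, rt
Reagents that add atoms: none
Why: Catalytic hydrogenation saturates the conjugated alkenes, while the di-ortho-substituted aryl ketones and the aryl methyl ethers are inert under neutral conditions.

**Step 7**
Reactants: 13 1,13-bis(2,3,5,6-tetramethoxy-4-methylphenyl)tridecane-1,13-dione
Product: 15 1,13-bis(2-hydroxy-3,5,6-trimethoxy-4-methylphenyl)tridecane-1,13-dione, via bis(aryloxydichloroborane) chelate 14 (not isolated)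
Conditions: BCl3 (1 M in CH2Cl2, 2.4 equiv), CH2Cl2, −78 → 0 °C; then H2O
Reagents that add atoms: none
Why: Chelation-controlled ether cleavage: BCl3 bound to the ketone oxygen cleaves only a methoxy group ortho to it, the six-membered boron chelate then shuts down further cleavage, and the two ortho methoxy groups of each ring are equivalent so only one product can form.

**Step 8**
Reactants: 15 1,13-bis(2-hydroxy-3,5,6-trimethoxy-4-methylphenyl)tridecane-1,13-dione
Product: 16 2,2'-(tridecane-1,13-diyl)bis(3,4,6-trimethoxy-5-methylphenol)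
Conditions: Et3SiH (6 equiv), CF3CO2H, CH2Cl2, 0 °C → rt
Reagents that add atoms: none
Why: Ionic hydrogenation deoxygenates the o-hydroxyaryl ketones to CH2 by hydride transfer from the silane to a benzylic cation that the electron-rich, fully substituted ring stabilises.

**Step 9**
Reactants: 16 2,2'-(tridecane-1,13-diyl)bis(3,4,6-trimethoxy-5-methylphenol)
Product: 17 (tridecane-1,13-diyl)bis(3,4,6-trimethoxy-5-methyl-2,1-phenylene) diacetate
Conditions: Ac2O, pyridine, DMAP (cat.), rt
Reagents that add atoms: acetic anhydride, CC(=O)OC(C)=O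
Why: DMAP-catalysed O-acylation converts the hindered phenols into acetates, which makes that oxygen electron-poor and non-oxidisable for the next step.

**Step 10**
Reactants: 17 (tridecane-1,13-diyl)bis(3,4,6-trimethoxy-5-methyl-2,1-phenylene) diacetate
Product: 18 (tridecane-1,13-diyl)bis(4-methoxy-5-methyl-3,6-dioxocyclohexa-1,4-diene-2,1-diyl) diacetate
Conditions: (NH4)2Ce(NO3)6 (5 equiv), MeCN/THF/H2O, 0 °C, 30 min
Reagents that add atoms: water, O
Why: Oxidative demethylation with (NH4)2Ce(NO3)6 converts the one para-dimethoxy pair of each ring into the p-quinone, because the other para pair contains the acetoxy group, which cannot be cleaved oxidatively.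

**Step 11**
Reactants: 18 (tridecane-1,13-diyl)bis(4-methoxy-5-methyl-3,6-dioxocyclohexa-1,4-diene-2,1-diyl) diacetate
Product: 20 3,3'-(tridecane-1,13-diyl)bis(2-hydroxy-5-methoxy-6-methyl-1,4-benzoquinone), via dipotassium bis-quinonolate 19 (not isolated)
Conditions: K2CO3 (1.1 equiv), MeOH/THF, 0 °C, 30 min; then 1 M HCl
Reagents that add atoms: none
Why: The acetoxyquinone is a vinylogous anhydride and undergoes fast transesterification (methanolysis) to the quinonolate, whose negative charge protects the remaining methoxy group until acidification gives the hydroxyquinone.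

**Compound list**
1 | 1,2,4,5-tetramethoxybenzene | COc1cc(OC)c(OC)cc1OC | starting material
2 | (2,3,5,6-tetramethoxyphenyl)lithium | [Li]c1c(OC)c(OC)cc(OC)c1OC | intermediate
3 | 2,3,5,6-tetramethoxytoluene | Cc1c(OC)c(OC)cc(OC)c1OC | intermediate
4 | (2,3,5,6-tetramethoxy-4-methylphenyl)lithium | [Li]c1c(OC)c(OC)c(C)c(OC)c1OC | intermediate
5 | lithium 1-[methoxy(methyl)amino]-1-(2,3,5,6-tetramethoxy-4-methylphenyl)ethan-1-olate | [Li]OC(C)(N(C)OC)c1c(OC)c(OC)c(C)c(OC)c1OC | intermediate
6 | 1-(2,3,5,6-tetramethoxy-4-methylphenyl)ethan-1-one | CC(=O)c1c(OC)c(OC)c(C)c(OC)c1OC | intermediate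
7 | nonane-1,9-diol | OCCCCCCCCCO | starting material
8 | nonanedial | O=CCCCCCCCC=O | intermediate
9 | lithium 1-(2,3,5,6-tetramethoxy-4-methylphenyl)ethen-1-olate | [Li]OC(=C)c1c(OC)c(OC)c(C)c(OC)c1OC | intermediate
10 | 3,11-dihydroxy-1,13-bis(2,3,5,6-tetramethoxy-4-methylphenyl)tridecane-1,13-dione (mixture of racemic and meso forms) | COc1c(OC)c(C)c(OC)c(OC)c1C(=O)CC(O)CCCCCCCC(O)CC(=O)c1c(OC)c(OC)c(C)c(OC)c1OC | intermediate
11 | 1,13-dioxo-1,13-bis(2,3,5,6-tetramethoxy-4-methylphenyl)tridecane-3,11-diyl dimethanesulfonate | COc1c(OC)c(C)c(OC)c(OC)c1C(=O)CC(OS(C)(=O)=O)CCCCCCCC(OS(C)(=O)=O)CC(=O)c1c(OC)c(OC)c(C)c(OC)c1OC | intermediate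
12 | (2E,11E)-1,13-bis(2,3,5,6-tetramethoxy-4-methylphenyl)trideca-2,11-diene-1,13-dione | COc1c(OC)c(C)c(OC)c(OC)c1C(=O)/C=C/CCCCCCC/C=C/C(=O)c1c(OC)c(OC)c(C)c(OC)c1OC | intermediate
13 | 1,13-bis(2,3,5,6-tetramethoxy-4-methylphenyl)tridecane-1,13-dione | COc1c(OC)c(C)c(OC)c(OC)c1C(=O)CCCCCCCCCCCC(=O)c1c(OC)c(OC)c(C)c(OC)c1OC | intermediate
14 | 1,13-bis{2-[(dichloroboranyl)oxy]-3,5,6-trimethoxy-4-methylphenyl}tridecane-1,13-dione (boron chelated by the ketone oxygen) | ClB(Cl)Oc1c(OC)c(C)c(OC)c(OC)c1C(=O)CCCCCCCCCCCC(=O)c1c(OB(Cl)Cl)c(OC)c(C)c(OC)c1OC | intermediate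
15 | 1,13-bis(2-hydroxy-3,5,6-trimethoxy-4-methylphenyl)tridecane-1,13-dione | Oc1c(OC)c(C)c(OC)c(OC)c1C(=O)CCCCCCCCCCCC(=O)c1c(O)c(OC)c(C)c(OC)c1OC | intermediate
16 | 2,2'-(tridecane-1,13-diyl)bis(3,4,6-trimethoxy-5-methylphenol) | Oc1c(OC)c(C)c(OC)c(OC)c1CCCCCCCCCCCCCc1c(O)c(OC)c(C)c(OC)c1OC | intermediate
17 | (tridecane-1,13-diyl)bis(3,4,6-trimethoxy-5-methyl-2,1-phenylene) diacetate | CC(=O)Oc1c(OC)c(C)c(OC)c(OC)c1CCCCCCCCCCCCCc1c(OC(C)=O)c(OC)c(C)c(OC)c1OC | intermediate
18 | (tridecane-1,13-diyl)bis(4-methoxy-5-methyl-3,6-dioxocyclohexa-1,4-diene-2,1-diyl) diacetate | CC(=O)OC1=C(CCCCCCCCCCCCCC2=C(OC(C)=O)C(=O)C(C)=C(OC)C2=O)C(=O)C(OC)=C(C)C1=O | intermediate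
19 | dipotassium salt of the target (both quinone OH groups deprotonated) | [K+].[K+].COC1=C(C)C(=O)C([O-])=C(CCCCCCCCCCCCCC2=C([O-])C(=O)C(C)=C(OC)C2=O)C1=O | intermediate
20 | 3,3'-(tridecane-1,13-diyl)bis(2-hydroxy-5-methoxy-6-methyl-1,4-benzoquinone), CNP0110425.0, achiral | COC1=C(C)C(=O)C(O)=C(CCCCCCCCCCCCCC2=C(O)C(=O)C(C)=C(OC)C2=O)C1=O | target

**Totals**
Total steps: 11. Longest linear sequence: 10 steps (1, 2, 4, 5, 6, 7, 8, 9, 10, 11 from compound 1); step 3 is a one-step side branch.

**Three steps most likely to fail, with fallbacks**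

Step 4 (two-fold aldol on a self-condensing dialdehyde; mono-adducts and retro-aldol are possible). The fallback sets out from 3 and comes back at 13, avoiding the dialdehyde and also steps 5 and 6. Compound 3 is lithiated as in step 2 and the aryllithium 4 is quenched with CO2 to give 2,3,5,6-tetramethoxy-4-methylbenzoic acid F1. Oxalyl chloride with catalytic DMF converts it into 2,3,5,6-tetramethoxy-4-methylbenzoyl chloride F2. Commercial dimethyl tridecanedioate is deprotonated at both ends with LiN(SiMe3)2 (4.4 equiv, THF, −78 °C; the second equivalent per site takes up the acidic β-keto ester proton) and acylated with F2 (2.2 equiv) in a double crossed Claisen condensation to give dimethyl 2,12-bis(2,3,5,6-tetramethoxy-4-methylbenzoyl)tridecanedioate F3. Krapcho demethoxycarbonylation of F3 (LiCl, wet DMSO, 150 °C) gives diketone 13.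

Step 7 (over-demethylation of the neighbouring methoxy groups, or mixtures from two reacting sites per molecule). The fallback sets out from 6 and comes back at 15, making the distinction on the small monomer where the stoichiometry is easy to control and the product can be purified before coupling. Ketone 6 with BCl3 (1.1 equiv, CH2Cl2, −78 °C) gives 1-(2-hydroxy-3,5,6-trimethoxy-4-methylphenyl)ethan-1-one F4. Benzylation (BnBr, K2CO3, DMF) gives 1-[2-(benzyloxy)-3,5,6-trimethoxy-4-methylphenyl]ethan-1-one F5. Aldol addition of its lithium enolate to nonanedial 8 as in step 4 gives 1,13-bis[2-(benzyloxy)-3,5,6-trimethoxy-4-methylphenyl]-3,11-dihydroxytridecane-1,13-dione F6. MsCl/Et3N as in step 5 gives (2E,11E)-1,13-bis[2-(benzyloxy)-3,5,6-trimethoxy-4-methylphenyl]trideca-2,11-diene-1,13-dione F7. Hydrogenation over Pd/C saturates both alkenes and cleaves both benzyl ethers in one operation, giving 15.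

Step 10 (the regiochemistry rests on the acetate steering the oxidation to the right para pair; the acetoxyquinone is also labile). The fallback sets out from 15 and comes back at 20, replacing the protecting-group argument by symmetry. In 15 the second methoxy group ortho to each ketone is cleaved as well (BBr3, CH2Cl2, −78 → 0 °C) to give 1,13-bis(2,6-dihydroxy-3,5-dimethoxy-4-methylphenyl)tridecane-1,13-dione F8. Et3SiH/CF3CO2H reduction gives 2,2'-(tridecane-1,13-diyl)bis(4,6-dimethoxy-5-methylbenzene-1,3-diol) F9. In F9 the two hydroxyls of each ring are equivalent, each has a para methoxy group, and oxidation of either p-methoxyphenol unit (PhI(OAc)2, MeCN/H2O, 0 °C) leaves the other hydroxyl next to the chain and the other methoxy next to the methyl, so target 20 forms directly without a protecting group.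

**Further compounds**
F1 | step 4 | 2,3,5,6-tetramethoxy-4-methylbenzoic acid | OC(=O)c1c(OC)c(OC)c(C)c(OC)c1OC
F2 | step 4 | 2,3,5,6-tetramethoxy-4-methylbenzoyl chloride | ClC(=O)c1c(OC)c(OC)c(C)c(OC)c1OC
F3 | step 4 | dimethyl 2,12-bis(2,3,5,6-tetramethoxy-4-methylbenzoyl)tridecanedioate (mixture of diastereomers) | COC(=O)C(CCCCCCCCCC(C(=O)OC)C(=O)c1c(OC)c(OC)c(C)c(OC)c1OC)C(=O)c1c(OC)c(OC)c(C)c(OC)c1OC
F4 | step 7 | 1-(2-hydroxy-3,5,6-trimethoxy-4-methylphenyl)ethan-1-one | CC(=O)c1c(O)c(OC)c(C)c(OC)c1OC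
F5 | step 7 | 1-[2-(benzyloxy)-3,5,6-trimethoxy-4-methylphenyl]ethan-1-one | CC(=O)c1c(OCc2ccccc2)c(OC)c(C)c(OC)c1OC
F6 | step 7 | 1,13-bis[2-(benzyloxy)-3,5,6-trimethoxy-4-methylphenyl]-3,11-dihydroxytridecane-1,13-dione (mixture of racemic and meso forms) | COc1c(OC)c(C)c(OC)c(OCc2ccccc2)c1C(=O)CC(O)CCCCCCCC(O)CC(=O)c1c(OCc2ccccc2)c(OC)c(C)c(OC)c1OC
F7 | step 7 | (2E,11E)-1,13-bis[2-(benzyloxy)-3,5,6-trimethoxy-4-methylphenyl]trideca-2,11-diene-1,13-dione | COc1c(OC)c(C)c(OC)c(OCc2ccccc2)c1C(=O)/C=C/CCCCCCC/C=C/C(=O)c1c(OCc2ccccc2)c(OC)c(C)c(OC)c1OC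
F8 | step 10 | 1,13-bis(2,6-dihydroxy-3,5-dimethoxy-4-methylphenyl)tridecane-1,13-dione | Oc1c(OC)c(C)c(OC)c(O)c1C(=O)CCCCCCCCCCCC(=O)c1c(O)c(OC)c(C)c(OC)c1O
F9 | step 10 | 2,2'-(tridecane-1,13-diyl)bis(4,6-dimethoxy-5-methylbenzene-1,3-diol) | Oc1c(OC)c(C)c(OC)c(O)c1CCCCCCCCCCCCCc1c(O)c(OC)c(C)c(OC)c1O
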